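The route rests on cutting the side chain (C11–C22, counted outward from ring carbon C9) between C16, the CH2 homoallylic to the C13=C14 alkene, and C17, the CH of the C17=C18 alkene. One operation, a hydroboration/B-alkyl Suzuki–Miyaura coupling, joins a C21 diol diene with a C9 (E)-alkenyl iodide. It exploits the C15–C16 ethylene bridge between two (E)-trisubstituted alkenes: in the precursor C15=C16 is a terminal vinyl group conjugated to C13=C14, which 9-BBN hydroborates at C16 only, so the hydroxyls at C3 and C8 of the decalin (rings A and B) need no protection. The diene comes from (+)-sclareolide by enzymatic C3 hydroxylation and three Wittig homologations; the iodide from 6-methylhept-5-en-2-one by carboalumination.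

Key step: step 8

Remark on the chemistry: ring carbons are numbered C1–C10 in the labdane manner (hydroxyls on C3 and C8, angular methyl on C10); lactols 3 and 5 and enol ether 4 are carried as mixtures at centres that disappear later; the C3-selective P450 BM3 variant of step 1 is assumed to be available by expression.

Step 1
Reactants: 1 (+)-sclareolide
Product: 2 3β-hydroxysclareolide (3S)
Conditions: engineered cytochrome P450 BM3 variant (C3-selective, E. coli lysate), NADP+ (cat.), Na2HPO3, phosphite dehydrogenase, air, potassium phosphate buffer pH 8.0 (50 mmol/L), 2 vol% EtOH, 25 °C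
Reagents that add atoms: dioxygen, O=O
Why: Cytochrome P450 monooxygenase hydroxylation (hydrogen abstraction by the iron-oxo species, then oxygen rebound with retention) at the equatorial C3–H, the known site for such variants on sclareolide, should give the 3S (3β) alcohol under enzyme control.

Step 2
Reactants: 2 3β-hydroxysclareolide
Product: 3 3β-hydroxysclareolide lactol (8α,12-epoxy-13,14,15,16-tetranorlabdane-3β,12-diol, C12 anomers)
Conditions: i-Bu2AlH (2.4 equiv), CH2Cl2, –78 °C; aq. KNaC4H4O6 work-up
Reagents that add atoms: none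
Why: Partial reduction of the γ-lactone to the lactol stops at the aluminium hemiacetal at –78 °C, the free C3 hydroxyl only consuming one equivalent of hydride and no skeletal stereocentre being touched.

Step 3
Reactants: 3 3β-hydroxysclareolide lactol
Product: 5 δ-lactol 8α,13-epoxy-14,15,16-trinorlabdane-3β,13-diol (C13 anomers), via enol ether 4 (not isolated)
Conditions: MeOCH2PPh3Cl (3.5 equiv), KOt-Bu (3.3 equiv), THF, 0 °C → rt; then aq. HCl (1 mol/L), THF, rt
Reagents that add atoms: (methoxymethyl)triphenylphosphonium chloride, [Cl-].COC[P+](c1ccccc1)(c1ccccc1)c1ccccc1; water, O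
Why: Wittig alkoxymethylenation of the open hydroxy-aldehyde form of 3 followed by acid hydrolysis of the enol ether is a one-carbon aldehyde homologation, and the new C13 aldehyde should be trapped by the C8 hydroxyl as the six-membered lactol.

Step 4
Reactants: 5 δ-lactol
Product: 6 (2E)-5-[(1R,2R,4aR,6S,8aS)-2,6-dihydroxy-2,5,5,8a-tetramethyldecahydronaphthalen-1-yl]-2-methylpent-2-enal
Conditions: Ph3P=C(CH3)CHO (1.5 equiv), toluene, 100 °C
Reagents that add atoms: 2-(triphenylphosphoranylidene)propanal, CC(C=O)=P(c1ccccc1)(c1ccccc1)c1ccccc1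
Why: Wittig olefination of the open form of 5 with a formyl-stabilised ylide is E-selective, so C13=C14 should form with the chain trans to the formyl group, and the hindered tertiary C8 hydroxyl should not add back under neutral conditions.

Step 5
Reactants: 6 (E)-enal
Product: 7 (1R,2R,4aR,6S,8aS)-2,5,5,8a-tetramethyl-1-[(3E)-4-methylhexa-3,5-dien-1-yl]decahydronaphthalene-2,6-diol
Conditions: Ph3PCH3Br (3.0 equiv), n-BuLi (2.8 equiv), THF, 0 °C; then 6, –78 °C → 0 °C
Reagents that add atoms: methyltriphenylphosphonium bromide, [Br-].C[P+](c1ccccc1)(c1ccccc1)c1ccccc1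
Why: Wittig methylenation attacks the enal carbonyl in 1,2-fashion and installs C16 as the terminal vinyl carbon without touching the C13=C14 geometry, the ylide being too weak a base to generate much of the C8 alkoxide.

Step 6
Reactants: 8 6-methylhept-5-en-2-one
Product: 10 6-methylhept-5-en-1-yne, via enol phosphate 9 (not isolated)
Conditions: LiN(i-Pr)2 (1.05 equiv), THF, –78 °C; ClP(O)(OEt)2, –78 °C → rt; then LiN(i-Pr)2 (2.3 equiv), THF, –78 °C → rt; aq. NH4Cl
Reagents that add atoms: none
Why: Kinetic deprotonation at the methyl group and O-phosphorylation give the terminal enol phosphate, from which amide base effects β-elimination to the terminal alkyne (methyl ketone to alkyne conversion), the trisubstituted alkene being inert.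

Step 7
Reactants: 10 6-methylhept-5-en-1-yne
Product: 12 (E)-1-iodo-2,6-dimethylhepta-1,5-diene, via alkenylalane 11 (not isolated)
Conditions: Me3Al (2.0 equiv), Cp2ZrCl2 (0.25 equiv), CH2Cl2, 0 °C → rt; then iodine (1.2 equiv), THF, –30 → 0 °C; aq. K2CO3
Reagents that add atoms: trimethylaluminium, C[Al](C)C; iodine, II
Why: Zirconium-catalysed syn-methylalumination of the terminal alkyne (Negishi carboalumination) places aluminium on the terminal carbon cis to the new methyl, and iodinolysis with retention should give the (E)-alkenyl iodide that fixes the C17=C18 geometry.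

Step 8
Reactants: 7 diol diene; 12 (E)-1-iodo-2,6-dimethylhepta-1,5-diene
Product: 14 (1R,2R,4aR,6S,8aS)-2,5,5,8a-tetramethyl-1-[(3E,7E)-4,8,12-trimethyltrideca-3,7,11-trien-1-yl]decahydronaphthalene-2,6-diol (the target), via trialkylborane 13 (not isolated)
Conditions: 9-BBN (3.4 equiv, as the dimer), THF, 0 °C → rt; then degassed aq. Cs2CO3 (3 mol/L), 12 (1.3 equiv), PdCl2(dppf) (5 mol%), AsPh3 (5 mol%), DMF, rt → 45 °C
Reagents that add atoms: none
Why: 9-BBN adds syn and anti-Markovnikov to the only monosubstituted alkene, the terminal vinyl C15=C16 of the conjugated diene, placing boron on C16 (the two hydroxyls are taken up as harmless B-alkoxy borinates with loss of H2); the base-activated borate then transfers its primary alkyl group to the alkenylpalladium iodide formed by oxidative addition of 12 to zerovalent palladium, and reductive elimination forms the C16–C17 bond. The closest known reaction type is the B-alkyl Suzuki–Miyaura coupling of alkyl-9-BBN reagents with (E)-alkenyl iodides, including monohydroboration of terminal 1,3-dienes to homoallylic boranes. No ring is closed and no stereocentre is created; the E geometry of C17=C18 is carried over from 12 because oxidative addition and reductive elimination both proceed with retention, and C13=C14 is not touched. The step needs regio- and chemoselective monohydroboration, which the steric demand of 9-BBN secures (terminal CH2 reacts far faster than a trisubstituted alkene, boron stays away from the substituted C15), and suppression of β-hydride elimination from the homoallylic alkylpalladium, which the wide bite angle of dppf together with AsPh3 secures. Aqueous base releases both hydroxyls from boron, so the target should be obtained directly.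

Compound list
1 | (+)-sclareolide, (3aR,5aS,9aS,9bR)-3a,6,6,9a-tetramethyldecahydronaphtho[2,1-b]furan-2(1H)-one | O=C1C[C@@H]2[C@@]3(C)CCCC(C)(C)[C@@H]3CC[C@@]2(C)O1 | starting material
2 | 3β-hydroxysclareolide, (3aR,5aR,7S,9aS,9bR)-7-hydroxy-3a,6,6,9a-tetramethyldecahydronaphtho[2,1-b]furan-2(1H)-one | O=C1C[C@@H]2[C@@]3(C)CC[C@H](O)C(C)(C)[C@@H]3CC[C@@]2(C)O1 | intermediate
3 | 3β-hydroxysclareolide lactol, (3aR,5aR,7S,9aS,9bR)-3a,6,6,9a-tetramethyldodecahydronaphtho[2,1-b]furan-2,7-diol (C2 anomers) | OC1C[C@@H]2[C@@]3(C)CC[C@H](O)C(C)(C)[C@@H]3CC[C@@]2(C)O1 | intermediate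
4 | enol ether, (1R,2R,4aR,6S,8aS)-1-(3-methoxyprop-2-en-1-yl)-2,5,5,8a-tetramethyldecahydronaphthalene-2,6-diol (E/Z mixture) | COC=CC[C@@H]1[C@@]2(C)CC[C@H](O)C(C)(C)[C@@H]2CC[C@@]1(C)O | intermediate
5 | δ-lactol, 8α,13-epoxy-14,15,16-trinorlabdane-3β,13-diol (C13 anomers; closed form of the 3-(decalinyl)propanal) | OC1CC[C@@H]2[C@@]3(C)CC[C@H](O)C(C)(C)[C@@H]3CC[C@@]2(C)O1 | intermediate
6 | (2E)-5-[(1R,2R,4aR,6S,8aS)-2,6-dihydroxy-2,5,5,8a-tetramethyldecahydronaphthalen-1-yl]-2-methylpent-2-enal | O=C/C(C)=C/CC[C@@H]1[C@@]2(C)CC[C@H](O)C(C)(C)[C@@H]2CC[C@@]1(C)O | intermediate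
7 | (1R,2R,4aR,6S,8aS)-2,5,5,8a-tetramethyl-1-[(3E)-4-methylhexa-3,5-dien-1-yl]decahydronaphthalene-2,6-diol | C=C/C(C)=C/CC[C@@H]1[C@@]2(C)CC[C@H](O)C(C)(C)[C@@H]2CC[C@@]1(C)O | intermediate
8 | 6-methylhept-5-en-2-one | CC(=O)CCC=C(C)C | starting material
9 | diethyl 6-methylhepta-1,5-dien-2-yl phosphate | C=C(CCC=C(C)C)OP(=O)(OCC)OCC | intermediate
10 | 6-methylhept-5-en-1-yne | C#CCCC=C(C)C | intermediate
11 | (E)-(2,6-dimethylhepta-1,5-dien-1-yl)dimethylalane | CC(C)=CCC/C(C)=C/[Al](C)C | intermediate
12 | (E)-1-iodo-2,6-dimethylhepta-1,5-diene | CC(C)=CCC/C(C)=C/I | intermediate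
13 | 9-[(3E)-6-(decalinyl)-4-methylhex-3-en-1-yl]-9-borabicyclo[3.3.1]nonane derived from 7, both hydroxyls carried as 9-BBN borinates | B1(C2CCCC1CCC2)CC/C(C)=C/CC[C@@H]3[C@@]4(C)CC[C@H](OB5C6CCCC5CCC6)C(C)(C)[C@@H]4CC[C@@]3(C)OB7C8CCCC7CCC8 | intermediate
14 | (1R,2R,4aR,6S,8aS)-2,5,5,8a-tetramethyl-1-[(3E,7E)-4,8,12-trimethyltrideca-3,7,11-trien-1-yl]decahydronaphthalene-2,6-diol | CC(C)=CCC/C(C)=C/CC/C(C)=C/CC[C@@H]1[C@@]2(C)CC[C@H](O)C(C)(C)[C@@H]2CC[C@@]1(C)O | target

Total step count: 8. Longest linear sequence: 6 (steps 1–5 and 8).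

Steps most likely to fail

Step 8. The hydroboration may be incomplete or unselective (borane consumed by the hydroxyls, second hydroboration of the diene), and the homoallylic borane may undergo β-hydride elimination or protodeboronation during coupling. The fallback sets out from 5 and 12 and comes back at 14. It still forms the C16–C17 bond, but from a C16 radical and without any hydrometalation. Addition of isopropenylmagnesium bromide to 5 would give the C13 allylic alcohol F1 as an epimer mixture. Johnson–Claisen rearrangement of F1 with triethyl orthoacetate and catalytic propionic acid at 140 °C would set the (E)-C13=C14 alkene and the C15–C16 bond in the ethyl ester F2. LiOH would give the acid F3, and N-hydroxyphthalimide with N,N'-diisopropylcarbodiimide the redox-active ester F4. Iodide 12 would be converted (t-BuLi, then ZnCl2) into the alkenylzinc chloride F5, and nickel-catalysed decarboxylative alkenylation of F4 with F5 (Ni(acac)2, 2,2'-bipyridine, THF/DMF, rt) would lead to 14.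

Step 3. Ring opening of the hindered lactol under the ylide may be sluggish, and the acid used for enol ether hydrolysis may dehydrate the new lactol or the tertiary alcohol. The fallback sets out from 3 and comes back at 5 without any acid. Seyferth–Gilbert homologation of 3 with the Ohira–Bestmann reagent (K2CO3, MeOH) would give the terminal alkyne F6. Anti-Markovnikov hydration of F6 by hydroboration with disiamylborane and buffered H2O2 oxidation would give the C13 aldehyde, which closes to 5.

Step 4. The weakly nucleophilic formyl ylide may react slowly with a lactol that opens reluctantly, and prolonged heating may cause over-homologation to the dienal or conjugate addition of the C8 hydroxyl. The fallback sets out from 5 and comes back at 6 through the ester oxidation level. The more reactive ylide Ph3P=C(CH3)CO2Et (toluene, 80 °C) would give the ethyl (E)-enoate F7. i-Bu2AlH (CH2Cl2, –78 °C) would reduce it to the allylic alcohol F8, and MnO2 (CH2Cl2, rt) would oxidise only the allylic hydroxyl to give 6.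

Further compounds
F1 | step 8 | (1R,2R,4aR,6S,8aS)-1-(3-hydroxy-4-methylpent-4-en-1-yl)-2,5,5,8a-tetramethyldecahydronaphthalene-2,6-diol (C13 epimers) | C=C(C)C(O)CC[C@@H]1[C@@]2(C)CC[C@H](O)C(C)(C)[C@@H]2CC[C@@]1(C)O
F2 | step 8 | ethyl (4E)-7-[(1R,2R,4aR,6S,8aS)-2,6-dihydroxy-2,5,5,8a-tetramethyldecahydronaphthalen-1-yl]-4-methylhept-4-enoate | CCOC(=O)CC/C(C)=C/CC[C@@H]1[C@@]2(C)CC[C@H](O)C(C)(C)[C@@H]2CC[C@@]1(C)O
F3 | step 8 | (4E)-7-[(1R,2R,4aR,6S,8aS)-2,6-dihydroxy-2,5,5,8a-tetramethyldecahydronaphthalen-1-yl]-4-methylhept-4-enoic acid | OC(=O)CC/C(C)=C/CC[C@@H]1[C@@]2(C)CC[C@H](O)C(C)(C)[C@@H]2CC[C@@]1(C)O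
F4 | step 8 | 1,3-dioxoisoindolin-2-yl (4E)-7-[(1R,2R,4aR,6S,8aS)-2,6-dihydroxy-2,5,5,8a-tetramethyldecahydronaphthalen-1-yl]-4-methylhept-4-enoate | O=C(CC/C(C)=C/CC[C@@H]1[C@@]2(C)CC[C@H](O)C(C)(C)[C@@H]2CC[C@@]1(C)O)ON1C(=O)c2ccccc2C1=O
F5 | step 8 | (E)-(2,6-dimethylhepta-1,5-dien-1-yl)zinc chloride | CC(C)=CCC/C(C)=C/[Zn]Cl
F6 | step 3 | (1R,2R,4aR,6S,8aS)-2,5,5,8a-tetramethyl-1-(prop-2-yn-1-yl)decahydronaphthalene-2,6-diol | C#CC[C@@H]1[C@@]2(C)CC[C@H](O)C(C)(C)[C@@H]2CC[C@@]1(C)O
F7 | step 4 | ethyl (2E)-5-[(1R,2R,4aR,6S,8aS)-2,6-dihydroxy-2,5,5,8a-tetramethyldecahydronaphthalen-1-yl]-2-methylpent-2-enoate | CCOC(=O)/C(C)=C/CC[C@@H]1[C@@]2(C)CC[C@H](O)C(C)(C)[C@@H]2CC[C@@]1(C)O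
F8 | step 4 | (1R,2R,4aR,6S,8aS)-1-[(3E)-5-hydroxy-4-methylpent-3-en-1-yl]-2,5,5,8a-tetramethyldecahydronaphthalene-2,6-diol | OC/C(C)=C/CC[C@@H]1[C@@]2(C)CC[C@H](O)C(C)(C)[C@@H]2CC[C@@]1(C)O
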